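If two products come from the same pair by steps of the same form, their ratio at birth does not depend on how the pair is dosed.

all flasks: time 2.0 h

| charge | starting material | partner | remark |
|---|---|---|---|
| noon | 20 mM | 80.0 mM (fed, over 50 min) | all else is in the flask from the start; the feed brings no volume worth counting |
| dusk | 20 mM (fed, over 50 min) | 80.0 mM | all else is in the flask from the start; the feed brings no volume worth counting |
| dawn | 20 mM | 80.0 mM | everything together at the start |
| spring | 20 mM (in portions, 4, over 50 min) | 80.0 mM | first portion at the start, last at 50 min |
| winter | 20 mM (fed, over 5.0 min) | 80.0 mM | all else is in the flask from the start; the feed brings no volume worth counting |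

    starting material + partner → second isomer (k1 = 0.0081 L mol⁻¹ s⁻¹)
    starting material + partner → isomer of the product A (k2 = 5.1 × 10⁻⁴ L mol⁻¹ s⁻¹)
    starting material + partner → target (k3 = 0.0029 L mol⁻¹ s⁻¹)
    2 starting material → self-condensation product (k4 = 0.010 L mol⁻¹ s⁻¹)
    target ⇌ isomer of the product B (K5 = 0.73, k5 = 2.3 × 10⁻⁵ s⁻¹)
    partner → decomposed reagent (k6 = 1.4 × 10⁻⁵ s⁻¹)

- the flask that comes out highest in share of target in target plus isomer of the product A, or "all alike" when all lie within 1.5 percentage points (noon / dusk / dawn / spring / winter / all alike)
- share of target in target plus isomer of the product A at the end, noon
- share of target in target plus isomer of the product A at the end, dusk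
- share of target in target plus isomer of the product A at the end, dawn
- share of target in target plus isomer of the product A at the end, spring
- share of target in target plus isomer of the product A at the end, winter

- percentages count the starting material that a species holds: one self-condensation product counts as two
- a doubled species enters its step squared and goes two at a time
- run time (noon): 2.0 h

Target and isomer of the product A each take one starting material and one partner, so their rates stand as their constants stand, whatever [starting material] and [partner] are. Target therefore makes up 85.0% of the pair as it forms. I call this the birth share, the share under kinetic control, and I carry it forward.

Now the clocks, fastest first. With the whole partner in, starting material lasts 18.1 min against the coupling steps. Self-condensation at the whole charge has a first half-life of 41.7 min, longer, and the slow feed runs 50 min. These clocks move how much of the pair forms and when, but they move both members alike, so the birth share stands.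

 Target and isomer of the product B relax toward each other in 5.10 h, longer than the 2.0 h run, and target would end at 57.8% of itself. Partner decays with a lifetime of 19.8 h, longer still, and that step takes nothing from either member of the pair.

So the share at the end is the birth share, lowered by the age of the target. The kept fraction falls exponentially from whole toward that end value over the relaxation time. The share is then the birth share times the kept fraction, over itself plus the 15.0% of isomer of the product A.

In dawn, target is about 1.70 h old, so it keeps 88.0% and I reckon 83.4%, and about the same for winter. With the feed's midpoint added, target in noon, dusk and spring is about 1.28 h old, which gives 83.7%. The gap of 0.3 percentage points is smaller than the margin, so I call them alike.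

The forecast gives 83.5% for noon, 83.8% for dusk, 83.3% for dawn, 83.7% for spring and 83.4% for winter, and answers all alike, since “feeding only shifts formation time slightly”. For noon the two reckonings part: the forecast has 83.5% and I have 83.7%.

The flasks give 83.7% for noon, 83.8% for dusk, 83.4% for dawn, 83.8% for spring and 83.4% for winter: all alike. Self-condensation product meanwhile stands at 39.1% in noon against 10.5% in dusk at 2.00 h. Spring read at 8.0 h is the further case: its target is about 7.28 h old and keeps 67.9%, so the birth share of 85.0% becomes 79.4%, and that flask reads 79.5%.

Its constants are those of an exercise.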